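Ring B of the target is read as an isoprene adduct. Its methyl-bearing C3 lies 1,4 to the spiro carbon C6, and the anti C2-Br/C3-Cl pair is what BrCl addition to a C2=C3 alkene leaves behind. Everything therefore rests on cutting C6–C1 and C5–C4. One catalytic enantioselective Diels–Alder reaction joins isoprene to a ring-A cyclohexanone that carries an exocyclic C6=C5 methylene next to the C11 gem-dimethyl group. It closes ring B, makes both bonds and fixes the spiro stereocentre. Ring A is then oxidised through the C7 ketone, the ring-B halogens are added late, and C8 is set last by reagent control.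

Key step: step 3

Numbering used (chamigrane): ring B = C1H2, C2HBr, C3(CH3)Cl, C4H2, C5H2, spiro C6. Ring A = C6, C7(=C14H2), C8H(OH), C9H=, C10(Br)=, C11(CH3)2. In this numbering the target is (2S,3S,6S,8R).

Assumption: the acid in step 3 is taken as whichever enantiomer delivers the (6R) adduct, since both BINOL antipodes are commercial. Its 3,3'-aryl group is a starting point for screening.

Remark: C1 and C5 are both CH2, so the two faces of ring A are nearly equivalent to an achiral reagent. C8 is therefore left unassigned until a catalyst-controlled reduction. The sp3 carbon–halogen bonds are made only after the strong-base, titanium and fluoride steps.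

Step 1
Reactants: 1 3-methylcyclohex-2-en-1-one; 2 N,N-dimethylmethylideneammonium iodide (Eschenmoser's salt)
Product: 4 2-[(dimethylamino)methyl]-3,3-dimethylcyclohexan-1-one (racemic), via lithium enolate 3 (not isolated)
Conditions: MeLi, CuI, Et2O, 0 °C (forms Me2CuLi); 1, −20 °C; then 2, THF, −78 °C to rt
Reagents that add atoms: methyllithium, [Li]C, delivered as lithium dimethylcuprate, [Li+].C[Cu-]C
Why: Conjugate addition of the Gilman cuprate creates the C11 gem-dimethyl carbon and unmasks the enolate only at the carbon between C=O and CMe2, where a Mannich reaction with the preformed iminium salt attaches the future C5; the stereocentre formed there is racemic and disappears in step 2.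

Step 2
Reactants: 4 2-[(dimethylamino)methyl]-3,3-dimethylcyclohexan-1-one
Product: 6 3,3-dimethyl-2-methylidenecyclohexan-1-one, via ammonium iodide 5 (not isolated)
Conditions: MeI, Et2O, rt; then NaHCO3, H2O/CH2Cl2, rt
Reagents that add atoms: none
Why: Quaternisation turns the amine into a leaving group and mild base triggers E1cB (Hofmann-type) elimination of the beta-ammonio ketone to the exocyclic enone, which is kept cold and dilute and used at once because alpha-methylene ketones dimerise by hetero-Diels–Alder reaction.

Step 3
Reactants: 6 3,3-dimethyl-2-methylidenecyclohexan-1-one; 7 isoprene (2-methylbuta-1,3-diene)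
Product: 8 (6R)-5,5,9-trimethylspiro[5.5]undec-8-en-1-one
Conditions: enantiopure imidodiphosphorimidate [(RO)2P(=NSO2CF3)]2NH, (RO)2 = 3,3'-bis[3,5-bis(trifluoromethyl)phenyl]-1,1'-binaphthalene-2,2'-diolate (3 mol %, handedness selected for 6R), 7 (10 equiv), CH2Cl2, −60 °C
Reagents that add atoms: none
Why: The strong confined acid protonates or tightly hydrogen-bonds the ketone of 6, which lowers the LUMO of the s-cis-locked C6=C5 enone, and isoprene adds in a concerted but asynchronous [4+2] cycloaddition in which C5–C4 bonding runs ahead of C6–C1 bonding. The closest known reaction type is the Brønsted-acid-catalysed enantioselective Diels–Alder reaction of alpha-methylene cycloalkanones with simple dienes, and the racemic thermal or Lewis-acid version is long established for this skeleton. Ring B is closed intermolecularly by cycloaddition, both of its new sigma bonds forming in the one step, and the junction is spiro because C6 is already a member of ring A. The only new stereocentre, C6, is set by the chiral pocket of the counter-anion, which leaves one enantioface of the exocyclic alkene open, while endo/exo topology has no stereochemical consequence because isoprene carries no terminal substituent. The step needs para regiochemistry and chemoselectivity over self-dimerisation of 6: the first follows from matching the large LUMO coefficient at the exocyclic CH2 with the large HOMO coefficient at the isoprene CH2 beside the methyl-bearing carbon, the second from excess diene, low temperature and the shielding of C6 by the neighbouring CMe2 group. That same CMe2 group makes 6 a slow substrate for a confined catalyst, and this is where the route places its risk.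

Step 4
Reactants: 8 (6R)-5,5,9-trimethylspiro[5.5]undec-8-en-1-one
Product: 9 (6R)-5,5,9-trimethylspiro[5.5]undeca-2,8-dien-1-one
Conditions: IBX (2 equiv), DMSO/fluorobenzene, 70 °C
Reagents that add atoms: none
Why: IBX dehydrogenation of a ketone through its enol can only run toward C8–C9 because C6 is quaternary and cannot go further because C11 is quaternary, and the isolated ring-B alkene is inert to the reagent.

Step 5
Reactants: 9 (6R)-5,5,9-trimethylspiro[5.5]undeca-2,8-dien-1-one
Product: 11 (6R)-4-bromo-5,5,9-trimethylspiro[5.5]undeca-2,8-dien-1-one (both epimers at C10), via silyl dienol ether 10 (not isolated)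
Conditions: TMSOTf, Et3N, CH2Cl2, 0 °C; then NBS (1.0 equiv), −78 °C, dark
Reagents that add atoms: N-bromosuccinimide, O=C1CCC(=O)N1Br
Why: Soft enolisation can only take the gamma hydrogen at C10, and the resulting 1-silyloxy-1,3-diene, far more nucleophilic than the ring-B alkene, is brominated by one equivalent of NBS at its gamma terminus (vinylogous halogenation of a silyl dienol ether), any C8 bromide being expected to drain to the conjugated isomer by allylic shift; the C10 configuration is irrelevant because C10 becomes sp2 in step 6.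

Step 6
Reactants: 11 (6R)-4-bromo-5,5,9-trimethylspiro[5.5]undeca-2,8-dien-1-one
Product: 13 (6R)-4-bromo-2-hydroxy-5,5,9-trimethylspiro[5.5]undeca-3,8-dien-1-one (both epimers at C8), via potassium dienolate 12 (not isolated)
Conditions: KN(SiMe3)2, THF, −78 °C; 2-(phenylsulfonyl)-3-phenyloxaziridine, −78 °C; AcOH quench
Reagents that add atoms: 2-(phenylsulfonyl)-3-phenyloxaziridine (Davis oxaziridine), O=S(=O)(c1ccccc1)N1OC1c1ccccc1
Why: Removal of the acidified C10–H gives the extended dienolate, which is oxidised at its alpha carbon C8 by the Davis oxaziridine (deconjugative alpha-hydroxylation of an extended enolate), the gamma carbon being blocked by Br and CMe2, so that C9=C10(Br) and the C8 oxygen appear together; isolated alkenes are not touched and the C8 epimer mixture is tolerated because C8 is reset in steps 10 and 12.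

Step 7
Reactants: 13 (6R)-4-bromo-2-hydroxy-5,5,9-trimethylspiro[5.5]undeca-3,8-dien-1-one
Product: 14 (6R)-4-bromo-5,5,9-trimethyl-2-[(triethylsilyl)oxy]spiro[5.5]undeca-3,8-dien-1-one (both epimers at C8)
Conditions: Et3SiCl, imidazole, CH2Cl2, 0 °C
Reagents that add atoms: chlorotriethylsilane, CC[Si](Cl)(CC)CC
Why: Standard silylation masks the alpha-ketol so that titanium cannot bind it as an enediolate in step 8, the small triethylsilyl group adding little bulk next to the hindered C7 carbonyl.

Step 8
Reactants: 14 (6R)-4-bromo-5,5,9-trimethyl-2-[(triethylsilyl)oxy]spiro[5.5]undeca-3,8-dien-1-one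
Product: 15 {[(6S)-4-bromo-5,5,9-trimethyl-1-methylidenespiro[5.5]undeca-3,8-dien-2-yl]oxy}triethylsilane (both epimers at C8; same spatial arrangement at C6, descriptor changes by priority)
Conditions: Cp2TiMe2 (3 equiv), toluene, 70 °C, dark
Reagents that add atoms: dimethyltitanocene Cp2TiMe2, [CH3-].[CH3-].[Ti+4].c1cc[cH-]c1.c1cc[cH-]c1
Why: Petasis methylenation through thermally formed Cp2Ti=CH2 and an oxatitanacyclobutane is non-basic, so the doubly activated C8–H is not enolised and the alkene stays beta,gamma, and it is run while the molecule holds no sp3 carbon–halogen bond that low-valent titanium by-products could reduce.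

Step 9
Reactants: 15 {[(6S)-4-bromo-5,5,9-trimethyl-1-methylidenespiro[5.5]undeca-3,8-dien-2-yl]oxy}triethylsilane
Product: 16 (6S)-4-bromo-5,5,9-trimethyl-1-methylidenespiro[5.5]undeca-3,8-dien-2-ol (both epimers at C8)
Conditions: Bu4NF, AcOH (1:1), THF, 0 °C
Reagents that add atoms: none
Why: Buffered fluoride cleaves the Si–O bond without acid, which the bis-allylic alcohol would not tolerate, and nothing else in the molecule responds to fluoride.

Step 10
Reactants: 16 (6S)-4-bromo-5,5,9-trimethyl-1-methylidenespiro[5.5]undeca-3,8-dien-2-ol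
Product: 17 (6S)-4-bromo-5,5,9-trimethyl-1-methylidenespiro[5.5]undeca-3,8-dien-2-one
Conditions: Dess–Martin periodinane, CH2Cl2, 0 °C
Reagents that add atoms: none
Why: Dess–Martin oxidation of the bis-allylic alcohol merges both C8 epimers into one cross-conjugated dienone and makes both ring-A alkenes electron-poor, which prepares the chemoselectivity of step 11.

Step 11
Reactants: 17 (6S)-4-bromo-5,5,9-trimethyl-1-methylidenespiro[5.5]undeca-3,8-dien-2-one
Product: 18 (6S,8S,9S)-4,8-dibromo-9-chloro-5,5,9-trimethyl-1-methylidenespiro[5.5]undec-3-en-2-one (chamigrane 2S,3S,6S; Br and Cl trans, both equatorial, Br on the C11 side and Cl on the C7 side of ring B)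
Conditions: NBS, Me3SiCl (forms BrCl), CH2Cl2, −78 to −30 °C, dark
Reagents that add atoms: N-bromosuccinimide, O=C1CCC(=O)N1Br; chlorotrimethylsilane, C[Si](C)(C)Cl
Why: Anti, Markovnikov bromochlorination of the only nucleophilic alkene: with the bulky C11 equatorial on ring B the C7(=CH2) arm is axial and covers one face of C2=C3, so the bromonium should form on the other face and chloride should open it at tertiary C3 from the C7 side, the adduct relaxing to the chair with Br and Cl equatorial, while an adduct opened at C2 can re-form the same bromonium and drain to this more stable isomer.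

Step 12
Reactants: 18 (6S,8S,9S)-4,8-dibromo-9-chloro-5,5,9-trimethyl-1-methylidenespiro[5.5]undec-3-en-2-one
Product: 19 (2R,6S,8S,9S)-4,8-dibromo-9-chloro-5,5,9-trimethyl-1-methylidenespiro[5.5]undec-3-en-2-ol (chamigrane 2S,3S,6S,8R), the target
Conditions: (S)-Me-CBS, (3aS)-1-methyl-3,3-diphenyltetrahydro-1H,3H-pyrrolo[1,2-c][1,3,2]oxazaborole (0.5 equiv), BH3·SMe2 (0.7 equiv), toluene, −40 °C; MeOH, then aqueous work-up
Reagents that add atoms: none
Why: Corey–Bakshi–Shibata reduction sets C8 by catalyst control, the fully substituted C7(=CH2) arm acting as the large group and the C9–H vinyl arm as the small group, so that the (S)-oxazaborolidine should give the (8R) carbinol by 1,2-delivery of hydride, with limited borane and low temperature sparing the alkenes and all carbon–halogen bonds.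

Compound list
1 | 3-methylcyclohex-2-en-1-one | CC1=CC(=O)CCC1 | starting material
2 | N,N-dimethylmethylideneammonium iodide (Eschenmoser's salt) | C[N+](C)=C.[I-] | starting material
3 | lithium 3,3-dimethylcyclohex-1-en-1-olate | [Li+].[O-]C1=CC(C)(C)CCC1 | intermediate
4 | 2-[(dimethylamino)methyl]-3,3-dimethylcyclohexan-1-one (racemic) | CN(C)CC1C(=O)CCCC1(C)C | intermediate
5 | [(2,2-dimethyl-6-oxocyclohexyl)methyl]trimethylammonium iodide | C[N+](C)(C)CC1C(=O)CCCC1(C)C.[I-] | intermediate
6 | 3,3-dimethyl-2-methylidenecyclohexan-1-one | C=C1C(=O)CCCC1(C)C | intermediate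
7 | isoprene | C=CC(C)=C | starting material
8 | (6R)-5,5,9-trimethylspiro[5.5]undec-8-en-1-one | O=C1CCCC(C)(C)[C@]12CCC(C)=CC2 | intermediate
9 | (6R)-5,5,9-trimethylspiro[5.5]undeca-2,8-dien-1-one | O=C1C=CCC(C)(C)[C@]12CCC(C)=CC2 | intermediate
10 | {[(6R)-5,5,9-trimethylspiro[5.5]undeca-1,3,8-trien-1-yl]oxy}trimethylsilane | C[Si](C)(C)OC1=CC=CC(C)(C)[C@]12CCC(C)=CC2 | intermediate
11 | (6R)-4-bromo-5,5,9-trimethylspiro[5.5]undeca-2,8-dien-1-one, both epimers at the CHBr carbon | O=C1C=CC(Br)C(C)(C)[C@]12CCC(C)=CC2 | intermediate
12 | potassium (6R)-4-bromo-5,5,9-trimethylspiro[5.5]undeca-1,3,8-trien-1-olate | [K+].[O-]C1=CC=C(Br)C(C)(C)[C@]12CCC(C)=CC2 | intermediate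
13 | (6R)-4-bromo-2-hydroxy-5,5,9-trimethylspiro[5.5]undeca-3,8-dien-1-one, both carbinol epimers | O=C1C(O)C=C(Br)C(C)(C)[C@]12CCC(C)=CC2 | intermediate
14 | (6R)-4-bromo-5,5,9-trimethyl-2-[(triethylsilyl)oxy]spiro[5.5]undeca-3,8-dien-1-one, both epimers | O=C1C(O[Si](CC)(CC)CC)C=C(Br)C(C)(C)[C@]12CCC(C)=CC2 | intermediate
15 | {[(6S)-4-bromo-5,5,9-trimethyl-1-methylidenespiro[5.5]undeca-3,8-dien-2-yl]oxy}triethylsilane, both epimers | C=C1C(O[Si](CC)(CC)CC)C=C(Br)C(C)(C)[C@]12CCC(C)=CC2 | intermediate
16 | (6S)-4-bromo-5,5,9-trimethyl-1-methylidenespiro[5.5]undeca-3,8-dien-2-ol, both carbinol epimers | C=C1C(O)C=C(Br)C(C)(C)[C@]12CCC(C)=CC2 | intermediate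
17 | (6S)-4-bromo-5,5,9-trimethyl-1-methylidenespiro[5.5]undeca-3,8-dien-2-one | C=C1C(=O)C=C(Br)C(C)(C)[C@]12CCC(C)=CC2 | intermediate
18 | (6S,8S,9S)-4,8-dibromo-9-chloro-5,5,9-trimethyl-1-methylidenespiro[5.5]undec-3-en-2-one | C=C1C(=O)C=C(Br)C(C)(C)[C@]12CC[C@](C)(Cl)[C@@H](Br)C2 | intermediate
19 | (2R,6S,8S,9S)-4,8-dibromo-9-chloro-5,5,9-trimethyl-1-methylidenespiro[5.5]undec-3-en-2-ol | C=C1[C@H](O)C=C(Br)C(C)(C)[C@]12CC[C@](C)(Cl)[C@@H](Br)C2 | target

Total step count: 12. Longest linear sequence: 12 steps (1 to 19).

Three steps most likely to fail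

Step 11. The bromonium may form on the face of ring B that carries C7 and then open in the stereoelectronically easy trans-diaxial way, or chloride may be captured at C2. Either would erode facial and positional selectivity. The fallback sets out from 8 and returns at 18, and it fixes the face with an internal nucleophile instead of sterics.
- LiAlH4 (Et2O, 0 °C) reduces 8 to the C7 carbinol (6R)-5,5,9-trimethylspiro[5.5]undec-8-en-1-ol F1. Either C7 epimer is usable.
- NBS (CH2Cl2, 0 °C) then effects bromoetherification, the reaction type that turns alpha-terpineol into a bromocineole. The C7 oxygen can reach C3 only from its own side of ring B, so bromine must sit on the other side of C2. This gives 2-bromo-3,7-epoxychamigrane F2 with a 2-oxabicyclo[2.2.2]octane core.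
- BCl3 (CH2Cl2, −78 °C) cleaves the tertiary C3–O bond. The C2 bromine bridges the developing cation from its own face and chloride enters where oxygen left, which gives 2-bromo-3-chlorochamigran-7-ol F3.
- Dess–Martin periodinane gives 2-bromo-3-chlorochamigran-7-one F4.
- The operations of steps 4 to 10 follow. IBX gives 2-bromo-3-chlorochamigr-8-en-7-one F5. TMSOTf/Et3N gives the trimethylsilyl dienol ether F6, and NBS gives 2,10-dibromo-3-chlorochamigr-8-en-7-one F7.
- KN(SiMe3)2 at −78 °C gives the potassium dienolate F8, and the Davis oxaziridine gives 2,10-dibromo-3-chloro-8-hydroxychamigr-9-en-7-one F9. Et3SiCl/imidazole gives the triethylsilyl ether F10.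
- Cp2Ti(μ-CH2)(μ-Cl)AlMe2 with pyridine in THF/toluene at −40 to 0 °C is used here because it needs no heating. It gives the C7-methylidene silyl ether F11.
- HF·pyridine gives 2,10-dibromo-3-chlorochamigra-7(14),9-dien-8-ol F12 as C8 epimers, and Dess–Martin oxidation delivers 18.

Step 3. The hindered dienophile may turn over slowly in the confined pocket, so that its dimerisation or acid-induced oligomerisation of isoprene competes. Enantioface discrimination may also be incomplete. The fallback sets out from 6 and 7 and returns at 8. It keeps the same bond formation but separates stereocontrol from it. Me2AlCl (CH2Cl2, −20 °C) promotes the cycloaddition to racemic 5,5,9-trimethylspiro[5.5]undec-8-en-1-one F13. Preparative supercritical-fluid chromatography on an amylose tris(3,5-dimethylphenylcarbamate) phase then separates 8 from its (6S) enantiomer F14.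

Step 8. The titanium methylidene may add sluggishly to a carbonyl flanked by the spiro quaternary carbon and the silyloxy-bearing C8. The reagent would then decay thermally and the beta,gamma alkene could drift into conjugation on long heating. The fallback sets out from 14 and returns at 15, and it is a two-stage Peterson olefination with a slimmer nucleophile. Me3SiCH2MgCl premixed with CeCl3 (THF, −78 °C) adds as a weakly basic organocerium reagent and gives the beta-hydroxysilane F15. KH (THF, 0 °C) then induces syn-elimination of silanolate to give 15.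

Further compounds
F1 | step 11 | (6R)-5,5,9-trimethylspiro[5.5]undec-8-en-1-ol, either C7 epimer | OC1CCCC(C)(C)[C@]12CCC(C)=CC2
F2 | step 11 | 2-bromo-3,7-epoxychamigrane (bridged bromo ether, Br anti to the C3 oxygen) | O1C2CCCC(C)(C)[C@]23CC[C@@]1(C)[C@@H](Br)C3
F3 | step 11 | 2-bromo-3-chlorochamigran-7-ol | OC1CCCC(C)(C)[C@]12CC[C@](C)(Cl)[C@@H](Br)C2
F4 | step 11 | 2-bromo-3-chlorochamigran-7-one | O=C1CCCC(C)(C)[C@]12CC[C@](C)(Cl)[C@@H](Br)C2
F5 | step 11 | 2-bromo-3-chlorochamigr-8-en-7-one | O=C1C=CCC(C)(C)[C@]12CC[C@](C)(Cl)[C@@H](Br)C2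
F6 | step 11 | trimethylsilyl dienol ether of F5 | C[Si](C)(C)OC1=CC=CC(C)(C)[C@]12CC[C@](C)(Cl)[C@@H](Br)C2
F7 | step 11 | 2,10-dibromo-3-chlorochamigr-8-en-7-one, both C10 epimers | O=C1C=CC(Br)C(C)(C)[C@]12CC[C@](C)(Cl)[C@@H](Br)C2
F8 | step 11 | potassium dienolate of F7 | [K+].[O-]C1=CC=C(Br)C(C)(C)[C@]12CC[C@](C)(Cl)[C@@H](Br)C2
F9 | step 11 | 2,10-dibromo-3-chloro-8-hydroxychamigr-9-en-7-one, both C8 epimers | O=C1C(O)C=C(Br)C(C)(C)[C@]12CC[C@](C)(Cl)[C@@H](Br)C2
F10 | step 11 | triethylsilyl ether of F9 | O=C1C(O[Si](CC)(CC)CC)C=C(Br)C(C)(C)[C@]12CC[C@](C)(Cl)[C@@H](Br)C2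
F11 | step 11 | C7-methylidene silyl ether | C=C1C(O[Si](CC)(CC)CC)C=C(Br)C(C)(C)[C@]12CC[C@](C)(Cl)[C@@H](Br)C2
F12 | step 11 | 2,10-dibromo-3-chlorochamigra-7(14),9-dien-8-ol, both C8 epimers | C=C1C(O)C=C(Br)C(C)(C)[C@]12CC[C@](C)(Cl)[C@@H](Br)C2
F13 | step 3 | racemic 5,5,9-trimethylspiro[5.5]undec-8-en-1-one | O=C1CCCC(C)(C)C12CCC(C)=CC2
F14 | step 3 | (6S)-5,5,9-trimethylspiro[5.5]undec-8-en-1-one | O=C1CCCC(C)(C)[C@@]12CCC(C)=CC2
F15 | step 8 | (6R)-4-bromo-5,5,9-trimethyl-2-[(triethylsilyl)oxy]-1-[(trimethylsilyl)methyl]spiro[5.5]undeca-3,8-dien-1-ol | C[Si](C)(C)CC1(O)C(O[Si](CC)(CC)CC)C=C(Br)C(C)(C)[C@]12CCC(C)=CC2
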